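**Plan**

- Retrosynthesis: the O–ethyl bond of a ring A phenol ether is cut last. Before it, two ring A C–C bonds are cut together (retro-[4+2]): the bond from the CH2-bearing carbon to its C–OH neighbour, and the bond from the acetyl-bearing carbon to its other C–OH neighbour.
- Enabling feature: ring A carries oxygen on three alternate carbons, with the acetyl carbon between two of them and the CH2-bearing carbon between two. The CH2-bearing carbon, C–OMe, CH and one C–OH form a 1,3-dimethoxy-1-silyloxy diene, and the remaining C–O and C–acetyl carbons form an acetyl alkynyl ether.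
- Further cuts: the bond from ring B to the side chain (Michael addition of acetylfilicinic acid to methyl 3-oxopent-4-enoate) and the two C–CH3 bonds of ring B.
- Forward order: ring B by dearomatising gem-dimethylation; side chain by Michael addition, stored as a cyclic methyl ketal; ketal opening and silylation to the diene; ring A last by cycloaddition–aromatisation; de-ethylation.
- Stereochemistry: the target has no stereocentre. The ketal carbon and the sp3 carbons of the cycloadduct are transient and need no control.

Key step: step 6

Assumption: the ketal of step 3 is drawn closed through the ring B oxygen remote from the acetyl group and the ring B silyl groups on the 3- and 5-oxygens; any other placement on the triketone oxygens would converge at the next ring-opening or hydrolysis.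

**Step 1**
Reactants: 1 2',4',6'-trihydroxyacetophenone
Product: 3 acetylfilicinic acid (2-acetyl-3,5-dihydroxy-4,4-dimethylcyclohexa-2,5-dien-1-one), via monomethylated acetophenone 2 (not isolated)
Conditions: MeI (2.2 equiv), NaOMe (3.2 equiv), MeOH, 0 °C → rt; 1 M HCl; chromatography or crystallisation
Reagents that add atoms: iodomethane, CI
Why: Twofold C-methylation of the phloroglucinol polyanion (dearomatising alkylation), in which the second methyl group should enter the carbon that already carries one and so turn the arene into the gem-dimethyl β-triketone, with under- and over-methylated by-products removed on purification.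

**Step 2**
Reactants: 4 methyl 5-methoxy-3-oxopentanoate
Product: 5 methyl 3-oxopent-4-enoate
Conditions: TsOH·H2O (cat.), PhH, reflux with removal of MeOH; short-path distillation; used at once
Reagents that add atoms: none
Why: Acid-catalysed β-elimination of methanol from the β-methoxy ketone, driven by removal of methanol, should give the conjugated vinyl ketone.

**Step 3**
Reactants: 3 acetylfilicinic acid, 5 methyl 3-oxopent-4-enoate
Product: 7 methyl 2-(6-acetyl-7-hydroxy-2-methoxy-8,8-dimethyl-5-oxo-3,4,5,8-tetrahydro-2H-chromen-2-yl)acetate (racemic), via Michael adduct 6 (not isolated)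
Conditions: 3 (1.1 equiv), Et3N (0.1 equiv), THF, 0 °C → rt; then MeOH, camphorsulfonic acid (0.3 equiv), 3 Å MS, rt
Reagents that add atoms: methanol, CO
Why: Michael addition of the cyclic β-triketone through its only ring CH carbon to the vinyl ketone, after which the neighbouring ring B enol should close onto the side-chain ketone as a hemiketal and acid-catalysed exchange with methanol (as known for enone adducts of 4-hydroxycoumarin) should fix it as the cyclic methyl ketal, whose stereocentre forms without control and is removed in step 4.

**Step 4**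
Reactants: 7 methyl 2-(6-acetyl-7-hydroxy-2-methoxy-8,8-dimethyl-5-oxo-3,4,5,8-tetrahydro-2H-chromen-2-yl)acetate
Product: 10 2-acetyl-6-[(2Z,4Z)-3,5-dimethoxy-5-(trimethylsilyloxy)penta-2,4-dien-1-yl]-4,4-dimethyl-3,5-bis(trimethylsilyloxy)cyclohexa-2,5-dien-1-one, via dilithium enoate 8 (not isolated), via trilithium dienolate 9 (not isolated)
Conditions: LiN(iPr)2 (commercial solution, 3.5 equiv), THF, −78 → 0 °C, recool to −78 °C; Me3SiCl (5 equiv), −78 °C → rt; volatiles removed in vacuo, pentane, filtration under Ar; crude diene used directly
Reagents that add atoms: chlorotrimethylsilane, C[Si](C)(C)Cl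
Why: After deprotonation of the ring B enol, the ester enolate should open the pyran ring by E1cB elimination (retro-oxa-Michael), expelling the vinylogous carboxylate oxygen of ring B in preference to methoxide, and a third equivalent of base then removes a γ-proton of the β-methoxy enoate so that Me3SiCl traps the ester dienolate and both ring B oxygens on oxygen (the standard γ-deprotonation/O-silylation route to 1,3-dialkoxy-1-silyloxy dienes); either enoate geometry leads to the same dienolate.

**Step 5**
Reactants: 11 ethoxyacetylene, 12 N-methoxy-N-methylacetamide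
Product: 15 4-ethoxybut-3-yn-2-one, via lithium ethoxyacetylide 13 (not isolated), via tetrahedral lithium adduct 14 (not isolated)
Conditions: n-BuLi (1.0 equiv), THF, −78 °C; then 12, −78 → −20 °C; sat. aq. NH4Cl, cold extraction; used promptly
Reagents that add atoms: none
Why: Deprotonation of the terminal alkyne and acylation of the acetylide by the Weinreb amide (Weinreb ketone synthesis), whose chelated tetrahedral adduct resists a second addition and should release the ynone only on mild protic quench.

**Step 6**
Reactants: 10 2-acetyl-6-[(2Z,4Z)-3,5-dimethoxy-5-(trimethylsilyloxy)penta-2,4-dien-1-yl]-4,4-dimethyl-3,5-bis(trimethylsilyloxy)cyclohexa-2,5-dien-1-one, 15 4-ethoxybut-3-yn-2-one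
Product: 18 2-acetyl-6-[(3-acetyl-2-ethoxy-4-hydroxy-6-methoxyphenyl)methyl]-3,5-dihydroxy-4,4-dimethylcyclohexa-2,5-dien-1-one, via cycloadduct 16 (not isolated), via silylated arene 17 (not isolated)
Conditions: 15 (1.5 equiv), PhMe, rt → 60 °C, Ar; then THF, 1 M HCl, rt
Reagents that add atoms: none
Why: The electron-rich diene 10 and the polarised alkynone 15 should combine in a normal-electron-demand Diels–Alder reaction, either concerted and asynchronous or stepwise by Mukaiyama–Michael addition followed by closure of the allenolate onto the silyloxycarbenium carbon, to give cyclohexa-1,4-diene 16. The closest known reaction type is the cycloaddition–aromatisation of 1,3-dialkoxy-1-silyloxybuta-1,3-dienes with acetylenic ketones and esters, which gives resorcinol derivatives. Ring A closes as a six-membered carbocycle by intermolecular [4+2] addition, the chain-bearing diene terminus bonding to the ethoxy-bearing alkyne carbon and the ketene acetal carbon to the acetyl-bearing alkyne carbon; 1,4-elimination of methanol from 16 should then give arene 17, and dilute acid removes the three silyl groups. Both sp3 carbons of 16 become aromatic, so no stereocentre has to be controlled and the configuration of the ketene acetal alkene does not matter. The step needs regioselectivity, which matched polarisation should secure: the diene is most nucleophilic at its terminal carbon, and the alkynone is electrophilic at the carbon β to the carbonyl, a position reinforced by the ethoxy donor, so the acetyl group ends up between the two oxygenated carbons.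

**Step 7**
Reactants: 18 2-acetyl-6-[(3-acetyl-2-ethoxy-4-hydroxy-6-methoxyphenyl)methyl]-3,5-dihydroxy-4,4-dimethylcyclohexa-2,5-dien-1-one
Product: 19 2-acetyl-6-[(3-acetyl-2,4-dihydroxy-6-methoxyphenyl)methyl]-3,5-dihydroxy-4,4-dimethylcyclohexa-2,5-dien-1-one
Conditions: BCl3 (5 equiv), CH2Cl2, −78 → 0 °C; then H2O
Reagents that add atoms: none
Why: BCl3-mediated ether cleavage directed by chelation to the aryl ketone, in which boron held between the carbonyl and the ortho ether oxygen activates the ethyl group for SN2 attack by chloride, while the para methyl ether cannot chelate and should survive at low temperature, and the boron chelates of ring B are hydrolysed on work-up.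

**Compound list**

1 | 2',4',6'-trihydroxyacetophenone | CC(=O)c1c(O)cc(O)cc1O | starting material
2 | 2',4',6'-trihydroxy-3'-methylacetophenone | CC(=O)c1c(O)cc(O)c(C)c1O | intermediate
3 | acetylfilicinic acid, 2-acetyl-3,5-dihydroxy-4,4-dimethylcyclohexa-2,5-dien-1-one | CC(=O)C1=C(O)C(C)(C)C(O)=CC1=O | intermediate
4 | methyl 5-methoxy-3-oxopentanoate | COCCC(=O)CC(=O)OC | starting material
5 | methyl 3-oxopent-4-enoate | C=CC(=O)CC(=O)OC | intermediate
6 | methyl 5-(5-acetyl-2,4-dihydroxy-3,3-dimethyl-6-oxocyclohexa-1,4-dien-1-yl)-3-oxopentanoate (open-chain form of the Michael adduct) | COC(=O)CC(=O)CCC1=C(O)C(C)(C)C(O)=C(C(C)=O)C1=O | intermediate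
7 | methyl 2-(6-acetyl-7-hydroxy-2-methoxy-8,8-dimethyl-5-oxo-3,4,5,8-tetrahydro-2H-chromen-2-yl)acetate, racemic | COC(=O)CC1(OC)CCC2=C(O1)C(C)(C)C(O)=C(C(C)=O)C2=O | intermediate
8 | dilithium salt (both ring B enol oxygens) of methyl (2E)-5-(5-acetyl-2,4-dihydroxy-3,3-dimethyl-6-oxocyclohexa-1,4-dien-1-yl)-3-methoxypent-2-enoate | [Li+].[Li+].COC(=O)/C=C(/OC)CCC1=C([O-])C(C)(C)C([O-])=C(C(C)=O)C1=O | intermediate
9 | trilithium salt formed from 8 by γ-deprotonation (ester dienolate plus ring B dienolate) | [Li+].[Li+].[Li+].CO/C([O-])=C/C(OC)=C/CC1=C([O-])C(C)(C)C([O-])=C(C(C)=O)C1=O | intermediate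
10 | 2-acetyl-6-[(2Z,4Z)-3,5-dimethoxy-5-(trimethylsilyloxy)penta-2,4-dien-1-yl]-4,4-dimethyl-3,5-bis(trimethylsilyloxy)cyclohexa-2,5-dien-1-one | CO/C(O[Si](C)(C)C)=C/C(OC)=C/CC1=C(O[Si](C)(C)C)C(C)(C)C(O[Si](C)(C)C)=C(C(C)=O)C1=O | intermediate
11 | ethoxyacetylene | CCOC#C | starting material
12 | N-methoxy-N-methylacetamide | CC(=O)N(C)OC | starting material
13 | lithium ethoxyacetylide | [Li+].[C-]#COCC | intermediate
14 | lithium 4-ethoxy-2-[methoxy(methyl)amino]but-3-yn-2-olate, racemic | [Li+].CCOC#CC(C)([O-])N(C)OC | intermediate
15 | 4-ethoxybut-3-yn-2-one | CCOC#CC(C)=O | intermediate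
16 | 2-acetyl-6-{[3-acetyl-2-ethoxy-4,6-dimethoxy-4-(trimethylsilyloxy)cyclohexa-2,5-dien-1-yl]methyl}-4,4-dimethyl-3,5-bis(trimethylsilyloxy)cyclohexa-2,5-dien-1-one, configuration at the two sp3 ring carbons undefined | CCOC1=C(C(C)=O)C(OC)(O[Si](C)(C)C)C=C(OC)C1CC2=C(O[Si](C)(C)C)C(C)(C)C(O[Si](C)(C)C)=C(C(C)=O)C2=O | intermediate
17 | 2-acetyl-6-{[3-acetyl-2-ethoxy-6-methoxy-4-(trimethylsilyloxy)phenyl]methyl}-4,4-dimethyl-3,5-bis(trimethylsilyloxy)cyclohexa-2,5-dien-1-one | CCOc1c(C(C)=O)c(O[Si](C)(C)C)cc(OC)c1CC2=C(O[Si](C)(C)C)C(C)(C)C(O[Si](C)(C)C)=C(C(C)=O)C2=O | intermediate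
18 | 2-acetyl-6-[(3-acetyl-2-ethoxy-4-hydroxy-6-methoxyphenyl)methyl]-3,5-dihydroxy-4,4-dimethylcyclohexa-2,5-dien-1-one | CCOc1c(C(C)=O)c(O)cc(OC)c1CC2=C(O)C(C)(C)C(O)=C(C(C)=O)C2=O | intermediate
19 | 2-acetyl-6-[(3-acetyl-2,4-dihydroxy-6-methoxyphenyl)methyl]-3,5-dihydroxy-4,4-dimethylcyclohexa-2,5-dien-1-one | COc1cc(O)c(C(C)=O)c(O)c1CC1=C(O)C(C)(C)C(O)=C(C(C)=O)C1=O | target

**Step count and risks**

Total: 7 steps. Longest linear sequence: 5 steps (steps 1, 3, 4, 6 and 7, from 1 to 19); steps 2 and 5 are one-step side branches.

Steps most likely to fail: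

1. Step 6. The ethoxy donor lowers the dienophilicity of 15 and the substituent on the diene terminus slows bond formation, so protodesilylation or thermal decay of 10, or 1,2-addition to the ketone of 15, may outrun the cycloaddition. The fallback sets out from 3 and comes back at 19. Compound 3 and commercial 2',6'-dihydroxy-4'-methoxyacetophenone F1 are stirred with aqueous formaldehyde in dilute aqueous KOH at room temperature. Knoevenagel condensation of 3 with formaldehyde, followed by Michael addition of a free ring carbon of F1 (both are equivalent), should form the methylene bridge and give 19 directly. The two symmetrical dimers would be removed by chromatography.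

2. Step 4. The third deprotonation has to take place on a species that already carries two negative charges. Precipitation of the polyanion, competing enolisation of the ring B acetyl group, or hydrolytic loss of the labile ring B silyl groups during isolation may leave acidic sites that destroy the ketene acetal. The fallback sets out from 4 and comes back at 18; it leaves ring B out of the diene and attaches it after the arene is made. Compound 4 with HC(OMe)3 and catalytic H2SO4 in MeOH should give methyl (2E)-3,5-dimethoxypent-2-enoate F2. LiN(iPr)2 then Me3SiCl at −78 °C should give (1Z,3Z)-1,3,5-trimethoxy-1-(trimethylsilyloxy)penta-1,3-diene F3. Cycloaddition–aromatisation of F3 with 15 under the conditions of step 6 should give 1-[2-ethoxy-6-hydroxy-4-methoxy-3-(methoxymethyl)phenyl]ethan-1-one F4. BF3·OEt2 in CH2Cl2 should then ionise the benzylic methyl ether of F4, whose cation is stabilised by two ortho alkoxy groups and the para hydroxyl, and Friedel–Crafts-type C-benzylation of 3 at its free ring carbon should give 18.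

3. Step 7. Chloride attack on an ethyl group is slower than on a methyl group, so forcing the cleavage may start to remove the para methyl ether or let the Lewis acid cleave and scramble the methylene bridge. The fallback sets out from 10 (with 12 as the acetyl source) and comes back at 19; it replaces the ethyl ether by a benzyl ether that is removed under neutral conditions. Benzyl alcohol, KH and trichloroethylene in THF should give benzyl (E)-1,2-dichlorovinyl ether F5. n-BuLi (2.2 equiv) at −78 °C converts F5 into lithium benzyloxyacetylide, which is acylated in the same flask with 12 to give 4-(benzyloxy)but-3-yn-2-one F6. Cycloaddition–aromatisation of 10 with F6 under the conditions of step 6 should give 2-acetyl-6-{[3-acetyl-2-(benzyloxy)-4-hydroxy-6-methoxyphenyl]methyl}-3,5-dihydroxy-4,4-dimethylcyclohexa-2,5-dien-1-one F7. Hydrogenolysis (H2, Pd/C, EtOAc, rt) should then give 19.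

**Further compounds**

F1 | step 6 | 2',6'-dihydroxy-4'-methoxyacetophenone | COc1cc(O)c(C(C)=O)c(O)c1
F2 | step 4 | methyl (2E)-3,5-dimethoxypent-2-enoate | COC(=O)/C=C(/OC)CCOC
F3 | step 4 | (1Z,3Z)-1,3,5-trimethoxy-1-(trimethylsilyloxy)penta-1,3-diene | CO/C(O[Si](C)(C)C)=C/C(OC)=C/COC
F4 | step 4 | 1-[2-ethoxy-6-hydroxy-4-methoxy-3-(methoxymethyl)phenyl]ethan-1-one | CCOc1c(COC)c(OC)cc(O)c1C(C)=O
F5 | step 7 | benzyl (E)-1,2-dichlorovinyl ether | Cl/C=C(/Cl)OCc1ccccc1
F6 | step 7 | 4-(benzyloxy)but-3-yn-2-one | CC(=O)C#COCc1ccccc1
F7 | step 7 | 2-acetyl-6-{[3-acetyl-2-(benzyloxy)-4-hydroxy-6-methoxyphenyl]methyl}-3,5-dihydroxy-4,4-dimethylcyclohexa-2,5-dien-1-one | CC(=O)c1c(O)cc(OC)c(CC2=C(O)C(C)(C)C(O)=C(C(C)=O)C2=O)c1OCc1ccccc1
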